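The target is read as a desymmetrised derivative of centrosymmetric cochliodinol, so everything rests on the bond between the quinone ring carbon next to the future C–OOH carbon and C3 of the second 5-prenylindole. The key step makes this bond by acid-promoted conjugate addition of 5-prenylindole to 2,5-dichloro-3-(5-prenylindol-3-yl)-1,4-benzoquinone, followed in the same flask by DDQ dehydrogenation. It exploits the single C–H carbon of the quinone ring (C6 of the precursor), a β-enone carbon para to the first indolyl-bearing carbon, and the enamine-like C3 of the indole pyrrole ring. The two chlorines hold the places of the later hydroxyl and hydroperoxyl groups.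

Key step: step 3

Remark on the chemistry: dichloride 8 and cochliodinol 10 are centrosymmetric, so their two indolyl–quinone bonds and their two C–O sites are equivalent, and replacing either hydroxyl of 10 gives the same hydroperoxide. No compound in the route has a stereocentre or a stereogenic double bond.

Step 1
Reactants: 1 5-bromo-1H-indole; 2 tributyl(3-methylbut-2-en-1-yl)stannane
Product: 3 5-(3-methylbut-2-en-1-yl)-1H-indole (5-prenylindole)
Conditions: Pd(PPh3)4 (5 mol %), DMF, 100 °C
Reagents that add atoms: none
Why: Stille cross-coupling, in which oxidative addition of zerovalent palladium into the C5–Br bond, transmetalation of the allylstannane and reductive elimination at the unsubstituted allyl terminus should give the linear prenyl arene, the free N–H being tolerated.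

Step 2
Reactants: 3 5-(3-methylbut-2-en-1-yl)-1H-indole; 4 2,5-dichloro-1,4-benzoquinone
Product: 6 2,5-dichloro-3-[5-(3-methylbut-2-en-1-yl)-1H-indol-3-yl]cyclohexa-2,5-diene-1,4-dione, via hydroquinone 5 (not isolated)
Conditions: 4 (2 equiv), HCl (conc. aq., cat.), THF, rt, dark; then DDQ (1 equiv), rt
Reagents that add atoms: none
Why: Acid-promoted Friedel–Crafts-type conjugate addition of indole C3 to one of the two equivalent C–H carbons of 4 gives hydroquinone 5, which DDQ dehydrogenates in the same flask, while the excess of 4 and the lower electrophilicity of the push–pull product 6 should hold the reaction at mono-addition.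

Step 3
Reactants: 6 2,5-dichloro-3-[5-(3-methylbut-2-en-1-yl)-1H-indol-3-yl]cyclohexa-2,5-diene-1,4-dione; 3 5-(3-methylbut-2-en-1-yl)-1H-indole
Product: 8 2,5-dichloro-3,6-bis[5-(3-methylbut-2-en-1-yl)-1H-indol-3-yl]cyclohexa-2,5-diene-1,4-dione, via hydroquinone 7 (not isolated)
Conditions: 3 (1.5 equiv), H2SO4 (cat.), THF, rt, dark; then DDQ (1.1 equiv), rt
Reagents that add atoms: none
Why: Protonation of the C4 carbonyl of 6 makes C6, the β-carbon of the C4=O/C5=C6 enone, electrophilic; the enamine-like C3 of indole 3 adds there, proton loss re-aromatises the indole and enolisation gives the fully substituted hydroquinone 7, which DDQ dehydrogenates in the same flask to quinone 8. The closest known reaction type is the acid-promoted conjugate addition of indoles to 2,5-dichloro-1,4-benzoquinones followed by DDQ oxidation, a Friedel–Crafts-type Michael addition that amounts to a dehydrogenative C–H/C–H coupling. No ring is closed and no stereocentre is formed. The step needs regioselectivity on both partners: C6 is the only C–H carbon of the quinone ring, and its activating carbonyl C4=O is only cross-conjugated with the indolyl donor on quinone C3, whereas ipso attack at C5–Cl would have to use the donor-deactivated C1=O and ipso attack at C2–Cl is blocked by the neighbouring indolyl group; on the indole, C3 is the most nucleophilic carbon of a 2,3-unsubstituted ring. Catalytic acid and brief exposure to DDQ are expected to leave the prenyl double bonds and both N–H groups untouched.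

Step 4
Reactants: 8 2,5-dichloro-3,6-bis[5-(3-methylbut-2-en-1-yl)-1H-indol-3-yl]cyclohexa-2,5-diene-1,4-dione
Product: 10 cochliodinol (2,5-dihydroxy-3,6-bis[5-(3-methylbut-2-en-1-yl)-1H-indol-3-yl]cyclohexa-2,5-diene-1,4-dione), via chlorohydroxyquinone 9 (not isolated)
Conditions: NaOH (2 M aq.), 1,4-dioxane, 80 °C, N2; then HCl (1 M), 0 °C
Reagents that add atoms: sodium hydroxide, [Na+].[OH-]
Why: Two successive addition–elimination displacements (vinylogous acyl substitution) of chloride by hydroxide, the second on the less electrophilic anion of 9 and therefore run hot, as in the known alkaline hydrolysis of 2,5-dichloro-3,6-di(indol-3-yl)quinones, to which prenyl and N–H groups are inert.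

Step 5
Reactants: 10 cochliodinol
Product: 11 hydroperoxycochliodinol (2-hydroperoxy-5-hydroxy-3,6-bis[5-(3-methylbut-2-en-1-yl)-1H-indol-3-yl]cyclohexa-2,5-diene-1,4-dione)
Conditions: H2O2 (anhydrous, ca. 2 M in Et2O, 10 equiv), camphor-10-sulfonic acid (10 mol %), Et2O/CH2Cl2, 0 °C to rt, dark; stopped at partial conversion, non-reductive aqueous work-up, 10 recycled
Reagents that add atoms: hydrogen peroxide, OO
Why: Proposed new method: the hydroxyquinone is a vinylogous carboxylic acid (HO–C2=C3–C4=O), so acid-catalysed addition of H2O2 to the hydroxyl-bearing carbon C2 through the protonated C4 carbonyl should give a gem-hydroxy hydroperoxide that loses water to restore the quinone as the vinylogous peroxy acid, with excess anhydrous H2O2 pulling the equilibrium over and the equivalence of the two hydroxyls of 10 removing any site-selectivity question; the closest known reaction types are the acid-catalysed equilibration of carboxylic acids with H2O2 to peroxy acids, the acid-catalysed conversion of ketones into gem-hydroperoxides, and the acid-catalysed exchange of the hydroxyls of 2,5-dihydroxy-1,4-benzoquinones for alkoxy groups.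

Compound list
1 | 5-bromo-1H-indole | Brc1ccc2[nH]ccc2c1 | starting material
2 | tributyl(3-methylbut-2-en-1-yl)stannane | CC(C)=CC[Sn](CCCC)(CCCC)CCCC | starting material
3 | 5-(3-methylbut-2-en-1-yl)-1H-indole (5-prenylindole) | CC(C)=CCc1ccc2[nH]ccc2c1 | intermediate
4 | 2,5-dichloro-1,4-benzoquinone | O=C1C=C(Cl)C(=O)C=C1Cl | starting material
5 | 2,5-dichloro-3-[5-(3-methylbut-2-en-1-yl)-1H-indol-3-yl]benzene-1,4-diol | CC(C)=CCc1ccc2[nH]cc(-c3c(Cl)c(O)cc(Cl)c3O)c2c1 | intermediate
6 | 2,5-dichloro-3-[5-(3-methylbut-2-en-1-yl)-1H-indol-3-yl]cyclohexa-2,5-diene-1,4-dione | CC(C)=CCc1ccc2[nH]cc(C3=C(Cl)C(=O)C=C(Cl)C3=O)c2c1 | intermediate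
7 | 2,5-dichloro-3,6-bis[5-(3-methylbut-2-en-1-yl)-1H-indol-3-yl]benzene-1,4-diol | CC(C)=CCc1ccc2[nH]cc(-c3c(Cl)c(O)c(-c4c[nH]c5ccc(CC=C(C)C)cc45)c(Cl)c3O)c2c1 | intermediate
8 | 2,5-dichloro-3,6-bis[5-(3-methylbut-2-en-1-yl)-1H-indol-3-yl]cyclohexa-2,5-diene-1,4-dione | CC(C)=CCc1ccc2[nH]cc(C3=C(Cl)C(=O)C(c4c[nH]c5ccc(CC=C(C)C)cc45)=C(Cl)C3=O)c2c1 | intermediate
9 | 2-chloro-5-hydroxy-3,6-bis[5-(3-methylbut-2-en-1-yl)-1H-indol-3-yl]cyclohexa-2,5-diene-1,4-dione | CC(C)=CCc1ccc2[nH]cc(C3=C(O)C(=O)C(c4c[nH]c5ccc(CC=C(C)C)cc45)=C(Cl)C3=O)c2c1 | intermediate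
10 | cochliodinol, 2,5-dihydroxy-3,6-bis[5-(3-methylbut-2-en-1-yl)-1H-indol-3-yl]cyclohexa-2,5-diene-1,4-dione | CC(C)=CCc1ccc2[nH]cc(C3=C(O)C(=O)C(c4c[nH]c5ccc(CC=C(C)C)cc45)=C(O)C3=O)c2c1 | intermediate
11 | hydroperoxycochliodinol, 2-hydroperoxy-5-hydroxy-3,6-bis[5-(3-methylbut-2-en-1-yl)-1H-indol-3-yl]cyclohexa-2,5-diene-1,4-dione | CC(C)=CCc1ccc2[nH]cc(C3=C(O)C(=O)C(c4c[nH]c5ccc(CC=C(C)C)cc45)=C(OO)C3=O)c2c1 | target

Total step count: 5. Longest linear sequence: 5 steps (1 → 3 → 6 → 8 → 10 → 11).

Steps most likely to fail

First, step 5, which bears the label "Proposed new method:". The perhydrolysis equilibrium may be established too slowly, so that acid-promoted addition of H2O2 across the prenyl double bonds, over-exchange to the bis-hydroperoxide or decomposition of the peroxide takes over. The fallback uses known reaction types and sets out from 8. Hydrolysis is stopped at the mono stage (NaOH, 2.2 equiv, THF/H2O, 0 °C to rt), where the hydroxyquinone anion protects the second chloride, and 9 is isolated after acidification. Addition–elimination on 9 with the caesium salt of 2-methoxyprop-2-yl hydroperoxide (COC(C)(C)OO, Cs2CO3, DMF, rt to 40 °C), a base-stable monoprotected form of H2O2, should give the peroxyketal 2-hydroxy-5-[(2-methoxypropan-2-yl)peroxy]-3,6-bis[5-(3-methylbut-2-en-1-yl)-1H-indol-3-yl]cyclohexa-2,5-diene-1,4-dione F1. Mild acid (AcOH/THF/H2O, rt) then cleaves the ketal and frees the hydroperoxide, coming back to the route at 11. In this sequence the free hydroperoxide is never exposed to base.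

Second, step 3. The conjugate addition may stall on the hindered, push–pull-deactivated quinone 6, and prolonged acid exposure may then oligomerise the indole or cyclise and hydrate the prenyl side chains. The fallback sets out from 3 and replaces acid-promoted addition to a C–H quinone by base-mediated addition–elimination on commercial tetrabromo-1,4-benzoquinone (bromanil), which needs neither acid nor an external oxidant. Indole 3 (1 equiv) and bromanil with Cs2CO3 in MeCN at rt should give 2,3,5-tribromo-6-[5-(3-methylbut-2-en-1-yl)-1H-indol-3-yl]cyclohexa-2,5-diene-1,4-dione F2. A second equivalent of 3 under the same conditions should displace the bromide para to the first indolyl-bearing carbon, the position served by the carbonyl that the indolyl donor does not deactivate, and give 2,5-dibromo-3,6-bis[5-(3-methylbut-2-en-1-yl)-1H-indol-3-yl]cyclohexa-2,5-diene-1,4-dione F3. Alkaline hydrolysis of F3 (NaOH aq., 1,4-dioxane, 80 °C; then HCl) comes back to the route at 10.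

Third, step 1. Allyl transfer may proceed with allylic transposition and give the 1,1-dimethylallyl isomer, or the stannane may be lost by protodestannylation. The fallback sets out from 1 and builds the prenyl group in two stages that cannot transpose. Suzuki–Miyaura coupling with allylboronic acid pinacol ester (Pd(dppf)Cl2, K2CO3, 1,4-dioxane/H2O, 80 °C) should give 5-(prop-2-en-1-yl)-1H-indole F4. Olefin cross-metathesis of F4 with 2-methylbut-2-ene (second-generation Grubbs catalyst, CH2Cl2, 40 °C) then caps the alkene as the prenyl group and comes back to the route at 3.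

Further compounds
F1 | step 5 | 2-hydroxy-5-[(2-methoxypropan-2-yl)peroxy]-3,6-bis[5-(3-methylbut-2-en-1-yl)-1H-indol-3-yl]cyclohexa-2,5-diene-1,4-dione | CC(C)=CCc1ccc2[nH]cc(C3=C(O)C(=O)C(c4c[nH]c5ccc(CC=C(C)C)cc45)=C(OOC(C)(C)OC)C3=O)c2c1
F2 | step 3 | 2,3,5-tribromo-6-[5-(3-methylbut-2-en-1-yl)-1H-indol-3-yl]cyclohexa-2,5-diene-1,4-dione | CC(C)=CCc1ccc2[nH]cc(C3=C(Br)C(=O)C(Br)=C(Br)C3=O)c2c1
F3 | step 3 | 2,5-dibromo-3,6-bis[5-(3-methylbut-2-en-1-yl)-1H-indol-3-yl]cyclohexa-2,5-diene-1,4-dione | CC(C)=CCc1ccc2[nH]cc(C3=C(Br)C(=O)C(c4c[nH]c5ccc(CC=C(C)C)cc45)=C(Br)C3=O)c2c1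
F4 | step 1 | 5-(prop-2-en-1-yl)-1H-indole | C=CCc1ccc2[nH]ccc2c1
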